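**Retrosynthetic overview**

1. Target 23 comes from 20 by hydrogenation of a C6 exocyclic methylene (H delivered from the O2 flank), desilylation and acetylation.
2. 20 comes from the monocyclic oxane 18 by cutting C5–C6 and C3–C4: in one flask an acyl radical 6‑exo‑dig closure builds the carbocycle (C5 selenoester onto alkyne carbon C6), then the C4 enolate is acylated across the ring by a phenyl carbonate on O2 (δ‑lactone, completing the bicyclo[2.2.2]octane).
3. Enabling feature: C4 is the single α‑carbon shared by the C3 lactone and C5 ketone carbonyls and lies 1,4 to the carbinol bridgehead C1 across the ring C4–C5–C6–C1–C7–C8. The O2–C3 bridge can therefore form only on the O2 face and fixes 4S from either C4 epimer; C6 is kept as an sp2 methylene so that only C4 can enolise.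
4. 18 comes from oxane 8, which carries two identical propanoate arms on C8: the axial C4′ alkoxide lactonises with the cis arm (sets C8), kinetic protonation sets C7, Felkin reduction of an ynone sets C1.
5. 8 comes from dihydropyranone 6 (Mukaiyama–Michael), made from Weinreb amide 3 and a β‑keto ester dianion, from ethyl (R)‑3‑hydroxybutanoate. Ring order: oxane, temporary bridged lactone, carbocycle, δ‑lactone.

Key step: step 13

Remark: locants C1–C8 and C2′–C6′ of the target are used for the same carbons in the intermediates; the carbon that becomes C4 is carried as an epimer mixture on purpose, and methyl 2‑methyl‑3‑oxopentanoate and 1‑methoxy‑1‑(trimethylsilyloxy)propene are taken as catalogue reagents.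

**Route**

Step 1
Reactants: 1 ethyl (3R)-3-hydroxybutanoate
Product: 2 ethyl (2R,3R)-3-hydroxy-2-methylbutanoate
Conditions: LiN(i-Pr)2 (2.2 equiv), THF, −50 °C; MeI, DMPU, −78 to −20 °C; aq. NH4Cl
Reagents that add atoms: iodomethane, CI
Why: Fráter–Seebach alkylation: the chelated alkoxide–enolate dianion should be methylated anti to the carbinol methyl, giving the 2,3‑anti ester and so setting C5′ next to the chiral‑pool centre C6′.

Step 2
Reactants: 2 ethyl (2R,3R)-3-hydroxy-2-methylbutanoate
Product: 3 (2R,3R)-3-hydroxy-N-methoxy-N,2-dimethylbutanamide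
Conditions: MeNH(OMe)·HCl, i-PrMgCl, THF, −20 to 0 °C
Reagents that add atoms: N,O-dimethylhydroxylamine hydrochloride, CNOC.Cl
Why: Weinreb amide formation by aminolysis of the ester with the chloromagnesium amide; the hydroxyl is carried as its magnesium alkoxide and the α‑centre should not be enolised.

Step 3
Reactants: 3 (2R,3R)-3-hydroxy-N-methoxy-N,2-dimethylbutanamide; 4 methyl 2-methyl-3-oxopentanoate (racemic)
Product: 6 methyl 2-[(2R,3R)-2,3,5-trimethyl-4-oxo-3,4-dihydro-2H-pyran-6-yl]propanoate (both epimers at the propanoate C2), via hydroxy diketo ester 5 (not isolated)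
Conditions: 4 (3 equiv), LiN(i-Pr)2 (6.2 equiv), THF, −78 to 0 °C; add 3, −78 to 0 °C; 1 M HCl; then p-TsOH·H2O (cat.), CH2Cl2, rt
Reagents that add atoms: none
Why: γ‑Acylation of the β‑keto ester dianion by the Weinreb amide (stable chelated adduct, no over‑addition), then acid‑catalysed hemiketalisation and dehydration of 5 to the vinylogous ester; the ring centres are those of 3 (2,3‑trans, also the more stable arrangement) and the side‑chain centre is left as a mixture.

Step 4
Reactants: 6 methyl 2-[(2R,3R)-2,3,5-trimethyl-4-oxo-3,4-dihydro-2H-pyran-6-yl]propanoate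
Product: 8 dimethyl 2,2′-[(3S,5R,6R)-3,5,6-trimethyl-4-oxooxane-2,2-diyl]dipropanoate (mixture at the two propanoate C2), via silyl enol ether 7 (not isolated)
Conditions: 1-methoxy-1-(trimethylsilyloxy)propene (2 equiv), Me3SiOTf (0.3 equiv), CH2Cl2, −78 to −40 °C; then 1 M HCl, THF, 0 °C
Reagents that add atoms: 1-methoxy-1-(trimethylsilyloxy)propene, CC=C(OC)O[Si](C)(C)C
Why: Mukaiyama–Michael addition: the silyl triflate turns the vinylogous ester into a cyclic 4‑silyloxy oxocarbenium ion that is captured at the future C8 by the silyl ketene acetal, and since the two arms are then identical the face of attack is immaterial; hydrolysis should protonate the enol ether axially, anti to the pseudoaxial arm, leaving the C3′ methyl equatorial.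

Step 5
Reactants: 8 dimethyl 2,2′-[(3S,5R,6R)-3,5,6-trimethyl-4-oxooxane-2,2-diyl]dipropanoate
Product: 10 methyl 2-[4,7,8,9-tetramethyl-3-oxo-2,6-dioxabicyclo[3.3.1]nonan-5-yl]propanoate (bridged lactone; mixture at the lactone α‑carbon C4 and at the propanoate C2), via hydroxy diester 9 (not isolated)
Conditions: LiBH(s-Bu)3, THF, −78 °C, then 0 °C; aq. NH4Cl
Reagents that add atoms: none
Why: Hindered‑hydride reduction: attack should be equatorial (the axial path is blocked by the axial arm on the neighbouring quaternary carbon), giving the axial C4′ alkoxide cis to both flanking methyls; this alkoxide can reach only the ester of the cis arm, so a desymmetrising lactonisation fixes the quaternary carbon C8.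

Step 6
Reactants: 10 methyl 2-[4,7,8,9-tetramethyl-3-oxo-2,6-dioxabicyclo[3.3.1]nonan-5-yl]propanoate (C4 epimer mixture)
Product: 12 the C4 epimer of 10 with the 4‑methyl on the exo face, syn to the 9‑methyl (C7 configuration of the target), via dilithium bis-enolate 11 (not isolated)
Conditions: LiN(i-Pr)2 (2.5 equiv), THF, −78 to −40 °C; then AcOH, THF, −78 °C
Reagents that add atoms: none
Why: Enolisation and kinetic protonation: the exo face of the lactone enolate is shielded by the 9‑methyl that lies 1,3‑diaxial over the lactone ring (as an angular methyl shields one face of a steroidal enolate), so the proton should arrive from the O6 side and both epimers converge on the contra‑thermodynamic isomer; the side‑chain ester is enolised and reprotonated without consequence.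

Step 7
Reactants: 12 bridged lactone with defined lactone α‑carbon
Product: 13 methyl 2-{4-hydroxy-2-[1-(methoxy(methyl)amino)-1-oxopropan-2-yl]-3,5,6-trimethyloxan-2-yl}propanoate (amide arm cis to the axial 4‑OH)
Conditions: AlMe3, MeNH(OMe)·HCl, CH2Cl2, 0 °C to rt; aq. tartaric acid
Reagents that add atoms: N,O-dimethylhydroxylamine hydrochloride, CNOC.Cl
Why: Weinreb aminolysis with the aluminium amide should open the strained bridged lactone (syn‑diaxial methyls) in preference to the hindered acyclic methyl ester; no stereocentre is touched.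

Step 8
Reactants: 13 hydroxy Weinreb amide
Product: 14 the 4‑O‑tert‑butyldimethylsilyl ether of 13
Conditions: t-BuMe2SiOTf, 2,6-lutidine, CH2Cl2, −78 to 0 °C
Reagents that add atoms: tert-butyldimethylsilyl trifluoromethanesulfonate, CC(C)(C)[Si](C)(C)OS(=O)(=O)C(F)(F)F
Why: Silylation of the hindered axial alcohol with the silyl triflate stops relactonisation and protects O4′ through the organometallic and basic steps.

Step 9
Reactants: 14 silyl ether Weinreb amide
Product: 15 methyl 2-{4-(tert-butyldimethylsilyloxy)-3,5,6-trimethyl-2-[3-oxopent-4-yn-2-yl]oxan-2-yl}propanoate (ynone)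
Conditions: HC≡CMgBr (5 equiv), THF, 0 °C to rt; aq. NH4Cl
Reagents that add atoms: ethynylmagnesium bromide, C#C[Mg]Br
Why: Weinreb ketone synthesis: the chelated adduct releases the ynone only on work‑up (no epimerisation at C7), and the alkynyl Grignard reagent is too weak a nucleophile for the hindered methyl ester.

Step 10
Reactants: 15 ynone
Product: 16 methyl 2-{4-(tert-butyldimethylsilyloxy)-2-[3-hydroxypent-4-yn-2-yl]-3,5,6-trimethyloxan-2-yl}propanoate (carbinol anti to the adjacent methyl; C1 configuration of the target)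
Conditions: NaBH4, CeCl3·7H2O, MeOH, −78 °C
Reagents that add atoms: none
Why: Luche 1,2‑reduction under Felkin–Anh control: hydride should add anti to the quaternary C8 substituent and past the small hydrogen of C7, giving the 7‑methyl/1‑hydroxy anti relationship.

Step 11
Reactants: 16 propargylic alcohol methyl ester
Product: 17 Se-phenyl 2-{4-(tert-butyldimethylsilyloxy)-2-[3-hydroxypent-4-yn-2-yl]-3,5,6-trimethyloxan-2-yl}propaneselenoate
Conditions: AlMe3, PhSeH, CH2Cl2, 0 °C to rt; used at once in step 12
Reagents that add atoms: benzeneselenol, [SeH]c1ccccc1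
Why: Ester to selenoester exchange with dimethylaluminium benzeneselenolate (driven by Al–O bond formation); the alcohol is held as an aluminium alkoxide, a reagent class that also opens lactones to stable hydroxy selenoesters.

Step 12
Reactants: 17 hydroxy selenoester
Product: 18 the O‑phenoxycarbonyl derivative (phenyl carbonate) of 17
Conditions: PhOC(O)Cl, pyridine, CH2Cl2, 0 °C
Reagents that add atoms: phenyl chloroformate, O=C(Cl)Oc1ccccc1
Why: Acylation of the propargylic alcohol puts the future C3 carbonyl carbon on O2 as an aryl carbonate, whose phenoxide leaving group should make the later Claisen step irreversible.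

Step 13
Reactants: 18 selenoester phenyl carbonate (both C4 epimers)
Product: 20 4′-(tert-butyldimethylsilyloxy)-3′,4,5′,6′,7-pentamethyl-6-methylidenespiro[2-oxabicyclo[2.2.2]octane-8,2′-oxane]-3,5-dione, via spirocyclic enone carbonate 19 (not isolated)
Conditions: (Me3Si)3SiH (1.2 equiv), AIBN (0.2 equiv), PhMe (5 mM), 85 °C, syringe pump; then −78 °C, THF, LiN(SiMe3)2 (1.5 equiv), to −40 °C; aq. NH4Cl
Reagents that add atoms: none
Why: Silyl radical abstraction of SePh from 18 gives the C5 acyl radical, which closes the cyclohexanone by 6‑exo‑dig attack on the internal alkyne carbon C6 (the known acyl selenide radical cyclisation onto alkynes), and the vinyl radical takes hydrogen from the silane to leave enone 19 with C6 as an sp2 methylene carbon. LiN(SiMe3)2 can then remove only the C4–H (C6 has no hydrogen, so β‑elimination of the C1 carbonate is shut off), and the C4 enolate attacks the phenyl carbonate on O2 across the ring in an intramolecular Claisen (Dieckmann‑type) C‑acylation, a 6‑exo‑trig acyl substitution through a boat that expels phenoxide and closes the δ‑lactone. Both C4 epimers pass through the same planar enolate and the quaternary centre can form only on the face that carries O2, so 4S is dictated by C1 (step 10): the step is stereoconvergent and creates no other stereocentre. It needs 6‑exo‑dig closure to outrun decarbonylation and silyl radical addition to the alkyne, which the secondary acyl radical, fast selenium transfer and slow silane addition should secure. It also needs C‑ rather than O‑acylation (the O‑acyl isomer would be an anti‑Bredt bridgehead enol carbonate) and acylation faster than β‑elimination of the oxane oxygen or conjugate addition to the enone, for which the low temperature and the irreversible intramolecular trap are relied on.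

Step 14
Reactants: 20 exocyclic methylene diketone
Product: 21 4′-(tert-butyldimethylsilyloxy)-3′,4,5′,6,6′,7-hexamethylspiro[2-oxabicyclo[2.2.2]octane-8,2′-oxane]-3,5-dione
Conditions: H2 (1 atm), RhCl(PPh3)3 (10 mol %), PhH, rt
Reagents that add atoms: none
Why: Homogeneous hydrogenation of the 1,1‑disubstituted alkene: the catalyst should approach from the flank of the unsubstituted O2–C3 bridge rather than past C7–H and C3′ of the oxane, placing the new 6‑methyl syn to C7 (6S), and the rhodium catalyst avoids hydrogenolysis of the allylic C1–O2 bond.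

Step 15
Reactants: 21 silyl ether
Product: 22 4′-hydroxy-3′,4,5′,6,6′,7-hexamethylspiro[2-oxabicyclo[2.2.2]octane-8,2′-oxane]-3,5-dione
Conditions: HF·pyridine, THF, 0 °C to rt
Reagents that add atoms: none
Why: Fluoride‑mediated desilylation under buffered acidic conditions, which should not enolise C6 or open the non‑enolisable β‑keto lactone.

Step 16
Reactants: 22 alcohol
Product: 23 (1R,3′R,4S,4′R,5′R,6S,6′R,7S,8S)-3′,4,5′,6,6′,7-hexamethyl-3,5-dioxospiro[2-oxabicyclo[2.2.2]octane-8,2′-oxan]-4′-yl acetate (target)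
Conditions: Ac2O, pyridine, DMAP (cat.), CH2Cl2, rt
Reagents that add atoms: acetic anhydride, CC(=O)OC(C)=O
Why: Nucleophile‑catalysed acetylation of the hindered axial alcohol; the 4′‑oxygen is trans to the C4 substituent on C8 and cannot reach either carbonyl, so no acyl migration is expected.

**Compound list**

1 | ethyl (3R)-3-hydroxybutanoate | CCOC(=O)C[C@@H](C)O | starting material
2 | ethyl (2R,3R)-3-hydroxy-2-methylbutanoate | CCOC(=O)[C@H](C)[C@@H](C)O | intermediate
3 | (2R,3R)-3-hydroxy-N-methoxy-N,2-dimethylbutanamide | CON(C)C(=O)[C@H](C)[C@@H](C)O | intermediate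
4 | methyl 2-methyl-3-oxopentanoate (racemic) | CCC(=O)C(C)C(=O)OC | starting material
5 | methyl (6R,7R)-7-hydroxy-2,4,6-trimethyl-3,5-dioxooctanoate (C2/C4 mixture, not isolated) | COC(=O)C(C)C(=O)C(C)C(=O)[C@H](C)[C@@H](C)O | intermediate
6 | methyl 2-[(2R,3R)-2,3,5-trimethyl-4-oxo-3,4-dihydro-2H-pyran-6-yl]propanoate (epimers at propanoate C2) | O=C1[C@H](C)[C@@H](C)OC(=C1C)C(C)C(=O)OC | intermediate
7 | dimethyl 2,2′-[(5R,6R)-3,5,6-trimethyl-4-(trimethylsilyloxy)-5,6-dihydro-2H-pyran-2,2-diyl]dipropanoate (not isolated) | C[Si](C)(C)OC=1[C@H](C)[C@@H](C)OC(C(C)C(=O)OC)(C(C)C(=O)OC)C=1C | intermediate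
8 | dimethyl 2,2′-[(3S,5R,6R)-3,5,6-trimethyl-4-oxooxane-2,2-diyl]dipropanoate (mixture at the propanoate C2 atoms) | O=C1[C@H](C)[C@@H](C)OC(C(C)C(=O)OC)(C(C)C(=O)OC)[C@@H]1C | intermediate
9 | dimethyl 2,2′-[4-hydroxy-3,5,6-trimethyloxane-2,2-diyl]dipropanoate, axial 4‑OH cis to 3‑ and 5‑methyl (not isolated) | O[C@@H]1[C@H](C)[C@@H](C)OC(C(C)C(=O)OC)(C(C)C(=O)OC)[C@@H]1C | intermediate
10 | methyl 2-[4,7,8,9-tetramethyl-3-oxo-2,6-dioxabicyclo[3.3.1]nonan-5-yl]propanoate (mixture at C4 and propanoate C2) | O=C1O[C@@H]2[C@H](C)[C@@H](C)O[C@@](C(C)C(=O)OC)([C@@H]2C)C1C | intermediate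
11 | dilithium bis-enolate of 10 (not isolated) | [Li]OC=1O[C@@H]2[C@H](C)[C@@H](C)O[C@@](C(C)=C(O[Li])OC)([C@@H]2C)C=1C | intermediate
12 | C4 epimer of 10 with 4‑methyl exo, syn to 9‑methyl | O=C1O[C@@H]2[C@H](C)[C@@H](C)O[C@@](C(C)C(=O)OC)([C@@H]2C)[C@H]1C | intermediate
13 | methyl 2-{4-hydroxy-2-[1-(methoxy(methyl)amino)-1-oxopropan-2-yl]-3,5,6-trimethyloxan-2-yl}propanoate | O[C@@H]1[C@H](C)[C@@H](C)O[C@@](C(C)C(=O)OC)([C@@H]1C)[C@@H](C)C(=O)N(C)OC | intermediate
14 | 4‑O‑tert‑butyldimethylsilyl ether of 13 | CC(C)(C)[Si](C)(C)O[C@@H]1[C@H](C)[C@@H](C)O[C@@](C(C)C(=O)OC)([C@@H]1C)[C@@H](C)C(=O)N(C)OC | intermediate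
15 | methyl 2-{4-(tert-butyldimethylsilyloxy)-3,5,6-trimethyl-2-[3-oxopent-4-yn-2-yl]oxan-2-yl}propanoate | CC(C)(C)[Si](C)(C)O[C@@H]1[C@H](C)[C@@H](C)O[C@@](C(C)C(=O)OC)([C@@H]1C)[C@@H](C)C(=O)C#C | intermediate
16 | methyl 2-{4-(tert-butyldimethylsilyloxy)-2-[3-hydroxypent-4-yn-2-yl]-3,5,6-trimethyloxan-2-yl}propanoate | CC(C)(C)[Si](C)(C)O[C@@H]1[C@H](C)[C@@H](C)O[C@@](C(C)C(=O)OC)([C@@H]1C)[C@@H](C)[C@H](C#C)O | intermediate
17 | Se-phenyl 2-{4-(tert-butyldimethylsilyloxy)-2-[3-hydroxypent-4-yn-2-yl]-3,5,6-trimethyloxan-2-yl}propaneselenoate | CC(C)(C)[Si](C)(C)O[C@@H]1[C@H](C)[C@@H](C)O[C@@](C(C)C(=O)[Se]c2ccccc2)([C@@H]1C)[C@@H](C)[C@H](C#C)O | intermediate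
18 | phenyl carbonate of 17 (key‑step precursor) | CC(C)(C)[Si](C)(C)O[C@@H]1[C@H](C)[C@@H](C)O[C@@](C(C)C(=O)[Se]c2ccccc2)([C@@H]1C)[C@@H](C)[C@H](C#C)OC(=O)Oc1ccccc1 | intermediate
19 | phenyl [4-(tert-butyldimethylsilyloxy)-2,3,5,7,11-pentamethyl-9-methylidene-8-oxo-1-oxaspiro[5.5]undecan-10-yl] carbonate (C7 epimers, not isolated) | CC(C)(C)[Si](C)(C)O[C@@H]1[C@H](C)[C@@H](C)O[C@@]2([C@@H]1C)[C@@H](C)[C@@H](OC(=O)Oc1ccccc1)C(=C)C(=O)C2C | intermediate
20 | 4′-(tert-butyldimethylsilyloxy)-3′,4,5′,6′,7-pentamethyl-6-methylidenespiro[2-oxabicyclo[2.2.2]octane-8,2′-oxane]-3,5-dione | CC(C)(C)[Si](C)(C)O[C@@H]1[C@H](C)[C@@H](C)O[C@@]2([C@@H]1C)[C@@H](C)[C@H]1OC(=O)[C@]2(C)C(=O)C1=C | intermediate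
21 | 4′-(tert-butyldimethylsilyloxy)-3′,4,5′,6,6′,7-hexamethylspiro[2-oxabicyclo[2.2.2]octane-8,2′-oxane]-3,5-dione | CC(C)(C)[Si](C)(C)O[C@@H]1[C@H](C)[C@@H](C)O[C@@]2([C@@H]1C)[C@@H](C)[C@H]1OC(=O)[C@]2(C)C(=O)[C@H]1C | intermediate
22 | 4′-hydroxy-3′,4,5′,6,6′,7-hexamethylspiro[2-oxabicyclo[2.2.2]octane-8,2′-oxane]-3,5-dione | O[C@@H]1[C@H](C)[C@@H](C)O[C@@]2([C@@H]1C)[C@@H](C)[C@H]1OC(=O)[C@]2(C)C(=O)[C@H]1C | intermediate
23 | (1R,3′R,4S,4′R,5′R,6S,6′R,7S,8S)-3′,4,5′,6,6′,7-hexamethyl-3,5-dioxospiro[2-oxabicyclo[2.2.2]octane-8,2′-oxan]-4′-yl acetate | CC(=O)O[C@@H]1[C@H](C)[C@@H](C)O[C@@]2([C@@H]1C)[C@@H](C)[C@H]1OC(=O)[C@]2(C)C(=O)[C@H]1C | target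

**Step count and risks**

Total step count: 16. Longest linear sequence: 16 steps (1 to 23; 4 enters at step 3).

Steps most likely to fail:

Step 13. The radical stage may be eroded by decarbonylation or by silyl radical addition to the alkyne, and the hindered C4 enolate may be acylated too slowly, so that β‑elimination of the oxane oxygen or conjugate addition of phenoxide to the enone takes over. The fallback sets out from 17 and returns at 20; it separates the two bond formations and changes the acyl donor. With the propargylic alcohol still free, 17 would be cyclised with Bu3SnH and AIBN in PhH at 80 °C to 4-(tert-butyldimethylsilyloxy)-10-hydroxy-2,3,5,7,11-pentamethyl-9-methylidene-1-oxaspiro[5.5]undecan-8-one F1. The alcohol would then be converted with 1,1′-carbonyldiimidazole in CH2Cl2 into [4-(tert-butyldimethylsilyloxy)-2,3,5,7,11-pentamethyl-9-methylidene-8-oxo-1-oxaspiro[5.5]undecan-10-yl] 1H-imidazole-1-carboxylate F2, whose more electrophilic N‑acyl imidazole should close the lactone to 20 on treatment with LiN(SiMe3)2 in THF at −78 °C.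

Step 6. Facial selectivity in the protonation may be poor, the hindered axial α‑hydrogen may be removed incompletely, or the enolate may lose the ring oxygen by β‑elimination. The fallback sets out from 6 and returns at 12; it moves the control of C7 into the carbon–carbon bond formation by reagent control. The chlorotitanium enolate of (4S)-4-benzyl-3-propanoyl-1,3-oxazolidin-2-one (TiCl4, i-Pr2NEt, CH2Cl2) would be added to 6 in an auxiliary‑controlled Michael addition (electrophile anti to the benzyl group of the chelated Z‑enolate, attack trans to the 6‑methyl) to give methyl 2-{2-[1-((4S)-4-benzyl-2-oxo-1,3-oxazolidin-3-yl)-1-oxopropan-2-yl]-3,5,6-trimethyl-4-oxooxan-2-yl}propanoate F3. Reduction with LiBH(s-Bu)3 as in step 5 should then let the axial alkoxide attack the imide carbonyl, expel the auxiliary and deliver 12 directly.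

Step 4. The silyl ketene acetal may fail to add to the fully substituted oxocarbenium carbon because of congestion at the new quaternary centre. The fallback sets out from 6 and returns at 10; it uses an unhindered nucleophile and brings in the methyl group later. Addition of 1-methoxy-1-(trimethylsilyloxy)ethene under the conditions of step 4 (axial attack trans to the 6‑methyl) should give methyl 2-[2-(2-methoxy-2-oxoethyl)-3,5,6-trimethyl-4-oxooxan-2-yl]propanoate F4. Reduction with LiBH(s-Bu)3 and lactonisation as in step 5 would give methyl 2-[7,8,9-trimethyl-3-oxo-2,6-dioxabicyclo[3.3.1]nonan-5-yl]propanoate F5, and enolisation with LiN(i-Pr)2 (1 equiv) and methylation with MeI should give 10 (methyl anti to the 9‑methyl), which step 6 then epimerises.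

**Further compounds**

F1 | step 13 | 4-(tert-butyldimethylsilyloxy)-10-hydroxy-2,3,5,7,11-pentamethyl-9-methylidene-1-oxaspiro[5.5]undecan-8-one | CC(C)(C)[Si](C)(C)O[C@@H]1[C@H](C)[C@@H](C)O[C@@]2([C@@H]1C)[C@@H](C)[C@@H](O)C(=C)C(=O)C2C
F2 | step 13 | [4-(tert-butyldimethylsilyloxy)-2,3,5,7,11-pentamethyl-9-methylidene-8-oxo-1-oxaspiro[5.5]undecan-10-yl] 1H-imidazole-1-carboxylate | CC(C)(C)[Si](C)(C)O[C@@H]1[C@H](C)[C@@H](C)O[C@@]2([C@@H]1C)[C@@H](C)[C@@H](OC(=O)n1ccnc1)C(=C)C(=O)C2C
F3 | step 6 | methyl 2-{2-[1-((4S)-4-benzyl-2-oxo-1,3-oxazolidin-3-yl)-1-oxopropan-2-yl]-3,5,6-trimethyl-4-oxooxan-2-yl}propanoate | O=C1[C@H](C)[C@@H](C)O[C@@](C(C)C(=O)OC)([C@@H]1C)[C@@H](C)C(=O)N1C(=O)OC[C@@H]1Cc1ccccc1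
F4 | step 4 | methyl 2-[2-(2-methoxy-2-oxoethyl)-3,5,6-trimethyl-4-oxooxan-2-yl]propanoate | O=C1[C@H](C)[C@@H](C)O[C@@](C(C)C(=O)OC)([C@@H]1C)CC(=O)OC
F5 | step 4 | methyl 2-[7,8,9-trimethyl-3-oxo-2,6-dioxabicyclo[3.3.1]nonan-5-yl]propanoate | O=C1O[C@@H]2[C@H](C)[C@@H](C)O[C@@](C(C)C(=O)OC)([C@@H]2C)C1
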